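**Strategy.** The oxocane (numbered O1, C2 carrying the enyne chain, C3–Cl, C4H2, C5–Cl, C6–OAc, C7H2, C8 carrying the bromopropyl group) is disconnected at O1–C2 and C3–C4. The C3/C5 1,3-dichloride flanking the C4 methylene, next to the ring oxygen, is read as a Kharasch adduct of a trichloroacetyl unit. In one flask, trichloroacetyl chloride acylates the C8 hydroxyl of an acyclic all-syn oct-1-ene-3,5,6-triol derivative, and the CuCl-generated C3 radical closes 8-endo onto the terminal alkene carbon C4, transferring chlorine to C5. The lactone carbonyl (C2) later receives the side chain; the surplus C3 chlorines are removed and C3 is set through a hydroxyl.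

Key step: step 6

Remark: ring compounds are numbered as oxocanes as above (side-chain carbinol carbon = C1'); TBS = tert-butyldimethylsilyl, NAP = naphthalen-2-ylmethyl, TIPS = triisopropylsilyl; compounds 1, 4, 8, 16 and 21 are assumed to be commercial.

Step 1
Reactants: 1 methyl (R)-2-hydroxybutanoate
Product: 2 methyl (R)-2-(NAP-oxy)butanoate
Conditions: 2-(bromomethyl)naphthalene, Ag2O, Et2O, rt, dark
Reagents that add atoms: 2-(bromomethyl)naphthalene (BrCc1ccc2ccccc2c1)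
Why: Silver-oxide-promoted Williamson-type O-alkylation under non-basic conditions should give the NAP ether without epimerising the α-stereocentre, NAP being chosen because it chelates in step 3 and is removed oxidatively in step 17.

Step 2
Reactants: 2 methyl (R)-2-(NAP-oxy)butanoate
Product: 3 (R)-2-(NAP-oxy)butanal
Conditions: i-Bu2AlH, CH2Cl2, −78 °C; aq. KNaC4H4O6 (potassium sodium tartrate)
Reagents that add atoms: none
Why: Low-temperature i-Bu2AlH partial reduction stops at the tetrahedral aluminium hemiacetal, which releases the aldehyde on work-up; the α-stereocentre is untouched and the aldehyde is used crude.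

Step 3
Reactants: 3 (R)-2-(NAP-oxy)butanal; 4 2-(trimethylsilyloxy)buta-1,3-diene
Product: 5 (5R,6R)-5-hydroxy-6-(NAP-oxy)oct-1-en-3-one
Conditions: MgBr2·OEt2, CH2Cl2, −78 → −20 °C; dilute aq. HCl work-up
Reagents that add atoms: none
Why: Chelation-controlled Mukaiyama aldol addition, in which MgBr2 holds the aldehyde and ether oxygens in a Cram chelate and the enol silane attacks the face away from the ethyl group, should set the new C5 carbinol (R) syn to C6.

Step 4
Reactants: 5 (5R,6R)-5-hydroxy-6-(NAP-oxy)oct-1-en-3-one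
Product: 6 (3S,5R,6R)-6-(NAP-oxy)oct-1-ene-3,5-diol
Conditions: Et2BOMe, NaBH4, THF/MeOH, −78 °C; aq. NH4Cl, then MeOH azeotrope
Reagents that add atoms: none
Why: Narasaka–Prasad reduction, in which the diethylboron chelate of the β-hydroxy ketone takes external hydride axially, should give the 1,3-syn diol and so set C3 (S), the enone being reduced only at the carbonyl.

Step 5
Reactants: 6 (3S,5R,6R)-6-(NAP-oxy)oct-1-ene-3,5-diol
Product: 7 (3S,5R,6R)-3-(TBS-oxy)-6-(NAP-oxy)oct-1-en-5-ol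
Conditions: TBSCl, imidazole, CH2Cl2, −20 → 0 °C
Reagents that add atoms: tert-butyldimethylsilyl chloride (CC(C)(C)[Si](C)(C)Cl)
Why: Kinetic mono-silylation should take the allylic C3 hydroxyl, which is much less hindered than the C5 hydroxyl flanked by the branched NAP-bearing C6; no stereocentre is formed.

Step 6
Reactants: 7 (3S,5R,6R)-3-(TBS-oxy)-6-(NAP-oxy)oct-1-en-5-ol; 8 trichloroacetyl chloride
Product: 10 (5S,6S,8R)-6-(TBS-oxy)-3,3,5-trichloro-8-[(1R)-1-(NAP-oxy)propyl]oxocan-2-one, via trichloroacetate ester 9 (not isolated)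
Conditions: 8, 2,6-lutidine, ClCH2CH2Cl, 0 °C; then dilution to 0.01 M, CuCl (30 mol%), tris(2-pyridylmethyl)amine (30 mol%), 80 °C
Reagents that add atoms: none
Why: O-Acylation of the free hydroxyl of 7 by 8 forms the O1–C2 bond and gives ester 9; monovalent copper then abstracts a chlorine atom from the CCl3 group, the electrophilic α,α-dichloro ester radical (C3) adds to the terminal alkene carbon (C4) to form the C3–C4 bond, and the secondary C5 radical takes chlorine back from the divalent copper chloride complex, regenerating monovalent copper. The closest known reaction type is the copper-catalysed Kharasch-type chlorine-atom-transfer radical cyclisation of ω-alkenyl trichloroacetates to medium-ring lactones. The eight-membered ring closes in the 8-endo-trig mode. The only new stereocentre, C5, is set in the chlorine-transfer step, where the copper chloride complex should approach the ring radical anti to the adjacent C6 silyloxy group and give the 5,6-trans (5S) chloride. The step needs 8-endo over 7-exo closure and cyclisation over intermolecular addition; the s-trans ester geometry, which a smaller exo transition state cannot accommodate, should secure the first and high dilution the second, while the unactivated ethers are inert to the catalyst.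

Step 7
Reactants: 10 (5S,6S,8R)-6-(TBS-oxy)-3,3,5-trichloro-8-[(1R)-1-(NAP-oxy)propyl]oxocan-2-one
Product: 11 (5S,6S,8R)-6-(TBS-oxy)-5-chloro-8-[(1R)-1-(NAP-oxy)propyl]oxocan-2-one
Conditions: Zn dust, AcOH/THF, 50 °C
Reagents that add atoms: none
Why: Zinc reductive dehalogenation of the activated α-chlorines (zinc enolates protonated at once by AcOH) should remove both C3 chlorines while the unactivated secondary C5 chloride is untouched; no stereocentre is affected.

Step 8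
Reactants: 11 (5S,6S,8R)-6-(TBS-oxy)-5-chloro-8-[(1R)-1-(NAP-oxy)propyl]oxocan-2-one
Product: 13 (3R,5S,6S,8R)-6-(TBS-oxy)-5-chloro-3-hydroxy-8-[(1R)-1-(NAP-oxy)propyl]oxocan-2-one, via potassium enolate 12 (not isolated)
Conditions: KN(SiMe3)2, THF, −78 °C; 2-(phenylsulfonyl)-3-phenyloxaziridine, −78 °C; AcOH quench
Reagents that add atoms: 2-(phenylsulfonyl)-3-phenyloxaziridine (O=S(=O)(c1ccccc1)N1OC1c1ccccc1)
Why: Enolate α-hydroxylation with an N-sulfonyloxaziridine, run entirely at −78 °C where 1,3-displacement of the C5 chloride by the enolate is slow, should deliver oxygen to C3 anti to the bulky C6 silyloxy group, that is on the face of the C8 side chain, giving the 3R alcohol.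

Step 9
Reactants: 13 (3R,5S,6S,8R)-6-(TBS-oxy)-5-chloro-3-hydroxy-8-[(1R)-1-(NAP-oxy)propyl]oxocan-2-one
Product: 15 (3R,5S,6S,8R)-3-acetoxy-6-(TBS-oxy)-5-chloro-8-[(1R)-1-(NAP-oxy)propyl]oxocan-2-yl acetate (C2 epimers), via lactol 14 (not isolated)
Conditions: i-Bu2AlH, CH2Cl2, −78 °C; then pyridine, DMAP, Ac2O, −78 → 0 °C
Reagents that add atoms: acetic anhydride (CC(=O)OC(C)=O)
Why: One-pot reductive acetylation, in which i-Bu2AlH deprotonates the C3 hydroxyl and reduces the lactone to the aluminium lactolate and both oxygens are acetylated in situ without ring opening, should give the diacetate; the C2 epimers converge in step 10.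

Step 10
Reactants: 15 (3R,5S,6S,8R)-3-acetoxy-6-(TBS-oxy)-5-chloro-8-[(1R)-1-(NAP-oxy)propyl]oxocan-2-yl acetate; 16 allyltrimethylsilane
Product: 17 (2S,3R,5S,6S,8R)-3-acetoxy-2-allyl-6-(TBS-oxy)-5-chloro-8-[(1R)-1-(NAP-oxy)propyl]oxocane
Conditions: 16, BF3·OEt2, CH2Cl2, −40 → 0 °C
Reagents that add atoms: none
Why: Hosomi–Sakurai C-glycosylation, in which BF3 ionises the anomeric acetate, the C3 acetate bridges the oxocarbenium ion on its own face by anchimeric assistance and the allylsilane attacks C2 from the opposite face, should set C2 (S) trans to C3–OAc and trans to the C8 side chain.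

Step 11
Reactants: 17 (2S,3R,5S,6S,8R)-3-acetoxy-2-allyl-6-(TBS-oxy)-5-chloro-8-[(1R)-1-(NAP-oxy)propyl]oxocane
Product: 18 (2S,3R,5S,6S,8R)-2-allyl-6-(TBS-oxy)-5-chloro-3-hydroxy-8-[(1R)-1-(NAP-oxy)propyl]oxocane
Conditions: K2CO3, MeOH, 0 °C → rt
Reagents that add atoms: none
Why: Mild base-catalysed methanolysis (transesterification) should free the C3 hydroxyl while silyl ether, NAP ether, chloride and all stereocentres stay intact.

Step 12
Reactants: 18 (2S,3R,5S,6S,8R)-2-allyl-6-(TBS-oxy)-5-chloro-3-hydroxy-8-[(1R)-1-(NAP-oxy)propyl]oxocane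
Product: 19 (2S,3S,5S,6S,8R)-2-allyl-6-(TBS-oxy)-3,5-dichloro-8-[(1R)-1-(NAP-oxy)propyl]oxocane
Conditions: (n-C8H17)3P, CCl4, toluene, 70 °C
Reagents that add atoms: tetrachloromethane (ClC(Cl)(Cl)Cl)
Why: Appel-type chlorination, in which chloride displaces the alkoxyphosphonium group by an SN2 process, should invert C3 to the 3S chloride, now cis to the C2 allyl group.

Step 13
Reactants: 19 (2S,3S,5S,6S,8R)-2-allyl-6-(TBS-oxy)-3,5-dichloro-8-[(1R)-1-(NAP-oxy)propyl]oxocane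
Product: 20 2-[(2S,3S,5S,6S,8R)-6-(TBS-oxy)-3,5-dichloro-8-[(1R)-1-(NAP-oxy)propyl]oxocan-2-yl]acetaldehyde
Conditions: OsO4 (cat.), NaIO4, 2,6-lutidine, dioxane/H2O, rt
Reagents that add atoms: sodium periodate ([Na+].[O-]I(=O)(=O)=O)
Why: Lemieux–Johnson oxidative cleavage (osmylation of the terminal alkene, then periodate cleavage of the diol) should give the aldehyde, with 2,6-lutidine suppressing over-oxidation.

Step 14
Reactants: 20 2-[(2S,3S,5S,6S,8R)-6-(TBS-oxy)-3,5-dichloro-8-[(1R)-1-(NAP-oxy)propyl]oxocan-2-yl]acetaldehyde; 21 1,3-bis(triisopropylsilyl)propyne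
Product: 22 (2S,3S,5S,6S,8R)-6-(TBS-oxy)-3,5-dichloro-8-[(1R)-1-(NAP-oxy)propyl]-2-[(2Z)-5-(TIPS)pent-2-en-4-yn-1-yl]oxocane
Conditions: 21, n-BuLi, THF, −20 °C; then 20, −78 → 0 °C
Reagents that add atoms: none
Why: Peterson olefination, in which the lithiated bis-silylpropyne adds to the aldehyde with the bulky silyl groups anti and the β-silyl alkoxide undergoes syn elimination, should give the Z-enyne.

Step 15
Reactants: 22 (2S,3S,5S,6S,8R)-6-(TBS-oxy)-3,5-dichloro-8-[(1R)-1-(NAP-oxy)propyl]-2-[(2Z)-5-(TIPS)pent-2-en-4-yn-1-yl]oxocane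
Product: 23 (2S,3S,5S,6S,8R)-3,5-dichloro-6-hydroxy-8-[(1R)-1-(NAP-oxy)propyl]-2-[(2Z)-pent-2-en-4-yn-1-yl]oxocane
Conditions: Bu4NF, AcOH, THF, 0 °C → rt
Reagents that add atoms: none
Why: Fluoride-mediated desilylation should cleave both the alkynyl C–Si bond and the C6 silyl ether, the acetic acid buffer keeping the liberated C6 hydroxyl protonated so that it does not close an epoxide onto the anti C5 chloride.

Step 16
Reactants: 23 (2S,3S,5S,6S,8R)-3,5-dichloro-6-hydroxy-8-[(1R)-1-(NAP-oxy)propyl]-2-[(2Z)-pent-2-en-4-yn-1-yl]oxocane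
Product: 24 (2S,3S,5S,6S,8R)-6-acetoxy-3,5-dichloro-8-[(1R)-1-(NAP-oxy)propyl]-2-[(2Z)-pent-2-en-4-yn-1-yl]oxocane
Conditions: Ac2O, pyridine, DMAP, CH2Cl2, rt
Reagents that add atoms: acetic anhydride (CC(=O)OC(C)=O)
Why: DMAP-catalysed acetylation of the only free hydroxyl (C6) should install the acetate of the target without touching any stereocentre.

Step 17
Reactants: 24 (2S,3S,5S,6S,8R)-6-acetoxy-3,5-dichloro-8-[(1R)-1-(NAP-oxy)propyl]-2-[(2Z)-pent-2-en-4-yn-1-yl]oxocane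
Product: 25 (2S,3S,5S,6S,8R)-6-acetoxy-3,5-dichloro-8-[(1R)-1-hydroxypropyl]-2-[(2Z)-pent-2-en-4-yn-1-yl]oxocane
Conditions: DDQ, CH2Cl2/aq. NaH2PO4–Na2HPO4 buffer, rt
Reagents that add atoms: none
Why: Oxidative cleavage of the NAP ether by DDQ (benzylic hydride abstraction, then hydrolysis of the oxocarbenium ion) should free the C1' alcohol without affecting the acetate, the chlorides or the enyne.

Step 18
Reactants: 25 (2S,3S,5S,6S,8R)-6-acetoxy-3,5-dichloro-8-[(1R)-1-hydroxypropyl]-2-[(2Z)-pent-2-en-4-yn-1-yl]oxocane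
Product: 26 (2S,3S,5S,6S,8R)-6-acetoxy-8-[(1S)-1-bromopropyl]-3,5-dichloro-2-[(2Z)-pent-2-en-4-yn-1-yl]oxocane
Conditions: CBr4, (n-C8H17)3P, toluene, 70 °C
Reagents that add atoms: tetrabromomethane (BrC(Br)(Br)Br)
Why: Appel-type bromination, with SN2 displacement of the alkoxyphosphonium group by bromide, should invert C1' from R to S and complete the target.

**Compound list**

1 | methyl (R)-2-hydroxybutanoate | CC[C@@H](O)C(=O)OC | starting material
2 | methyl (R)-2-(naphthalen-2-ylmethoxy)butanoate | CC[C@@H](OCc1ccc2ccccc2c1)C(=O)OC | intermediate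
3 | (R)-2-(naphthalen-2-ylmethoxy)butanal | CC[C@@H](OCc1ccc2ccccc2c1)C=O | intermediate
4 | 2-(trimethylsilyloxy)buta-1,3-diene | C=CC(=C)O[Si](C)(C)C | starting material
5 | (5R,6R)-5-hydroxy-6-(naphthalen-2-ylmethoxy)oct-1-en-3-one | CC[C@@H](OCc1ccc2ccccc2c1)[C@H](O)CC(=O)C=C | intermediate
6 | (3S,5R,6R)-6-(naphthalen-2-ylmethoxy)oct-1-ene-3,5-diol | CC[C@@H](OCc1ccc2ccccc2c1)[C@H](O)C[C@H](O)C=C | intermediate
7 | (3S,5R,6R)-3-[(tert-butyldimethylsilyl)oxy]-6-(naphthalen-2-ylmethoxy)oct-1-en-5-ol | CC[C@@H](OCc1ccc2ccccc2c1)[C@H](O)C[C@H](O[Si](C)(C)C(C)(C)C)C=C | intermediate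
8 | trichloroacetyl chloride | ClC(Cl)(Cl)C(Cl)=O | starting material
9 | (3S,5R,6R)-3-[(tert-butyldimethylsilyl)oxy]-6-(naphthalen-2-ylmethoxy)oct-1-en-5-yl 2,2,2-trichloroacetate | CC[C@@H](OCc1ccc2ccccc2c1)[C@H](OC(=O)C(Cl)(Cl)Cl)C[C@H](O[Si](C)(C)C(C)(C)C)C=C | intermediate (not isolated)
10 | (5S,6S,8R)-6-[(tert-butyldimethylsilyl)oxy]-3,3,5-trichloro-8-[(1R)-1-(naphthalen-2-ylmethoxy)propyl]oxocan-2-one | O=C1O[C@@H]([C@H](OCc2ccc3ccccc3c2)CC)C[C@H](O[Si](C)(C)C(C)(C)C)[C@@H](Cl)CC1(Cl)Cl | intermediate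
11 | (5S,6S,8R)-6-[(tert-butyldimethylsilyl)oxy]-5-chloro-8-[(1R)-1-(naphthalen-2-ylmethoxy)propyl]oxocan-2-one | O=C1O[C@@H]([C@H](OCc2ccc3ccccc3c2)CC)C[C@H](O[Si](C)(C)C(C)(C)C)[C@@H](Cl)CC1 | intermediate
12 | potassium (5S,6S,8R)-6-[(tert-butyldimethylsilyl)oxy]-5-chloro-8-[(1R)-1-(naphthalen-2-ylmethoxy)propyl]-5,6,7,8-tetrahydro-4H-oxocin-2-olate (enolate of 11) | [K+].[O-]C=1O[C@@H]([C@H](OCc2ccc3ccccc3c2)CC)C[C@H](O[Si](C)(C)C(C)(C)C)[C@@H](Cl)CC=1 | intermediate (not isolated)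
13 | (3R,5S,6S,8R)-6-[(tert-butyldimethylsilyl)oxy]-5-chloro-3-hydroxy-8-[(1R)-1-(naphthalen-2-ylmethoxy)propyl]oxocan-2-one | O=C1O[C@@H]([C@H](OCc2ccc3ccccc3c2)CC)C[C@H](O[Si](C)(C)C(C)(C)C)[C@@H](Cl)C[C@H]1O | intermediate
14 | (3R,5S,6S,8R)-6-[(tert-butyldimethylsilyl)oxy]-5-chloro-8-[(1R)-1-(naphthalen-2-ylmethoxy)propyl]oxocane-2,3-diol (lactol, present as its aluminium alkoxide; C2 epimers) | OC1O[C@@H]([C@H](OCc2ccc3ccccc3c2)CC)C[C@H](O[Si](C)(C)C(C)(C)C)[C@@H](Cl)C[C@H]1O | intermediate (not isolated)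
15 | (3R,5S,6S,8R)-3-acetoxy-6-[(tert-butyldimethylsilyl)oxy]-5-chloro-8-[(1R)-1-(naphthalen-2-ylmethoxy)propyl]oxocan-2-yl acetate (C2 epimers) | CC(=O)OC1O[C@@H]([C@H](OCc2ccc3ccccc3c2)CC)C[C@H](O[Si](C)(C)C(C)(C)C)[C@@H](Cl)C[C@H]1OC(C)=O | intermediate
16 | allyltrimethylsilane | C=CC[Si](C)(C)C | starting material
17 | (2S,3R,5S,6S,8R)-3-acetoxy-2-allyl-6-[(tert-butyldimethylsilyl)oxy]-5-chloro-8-[(1R)-1-(naphthalen-2-ylmethoxy)propyl]oxocane | C=CC[C@@H]1O[C@@H]([C@H](OCc2ccc3ccccc3c2)CC)C[C@H](O[Si](C)(C)C(C)(C)C)[C@@H](Cl)C[C@H]1OC(C)=O | intermediate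
18 | (2S,3R,5S,6S,8R)-2-allyl-6-[(tert-butyldimethylsilyl)oxy]-5-chloro-3-hydroxy-8-[(1R)-1-(naphthalen-2-ylmethoxy)propyl]oxocane | C=CC[C@@H]1O[C@@H]([C@H](OCc2ccc3ccccc3c2)CC)C[C@H](O[Si](C)(C)C(C)(C)C)[C@@H](Cl)C[C@H]1O | intermediate
19 | (2S,3S,5S,6S,8R)-2-allyl-6-[(tert-butyldimethylsilyl)oxy]-3,5-dichloro-8-[(1R)-1-(naphthalen-2-ylmethoxy)propyl]oxocane | C=CC[C@@H]1O[C@@H]([C@H](OCc2ccc3ccccc3c2)CC)C[C@H](O[Si](C)(C)C(C)(C)C)[C@@H](Cl)C[C@@H]1Cl | intermediate
20 | 2-[(2S,3S,5S,6S,8R)-6-[(tert-butyldimethylsilyl)oxy]-3,5-dichloro-8-[(1R)-1-(naphthalen-2-ylmethoxy)propyl]oxocan-2-yl]acetaldehyde | O=CC[C@@H]1O[C@@H]([C@H](OCc2ccc3ccccc3c2)CC)C[C@H](O[Si](C)(C)C(C)(C)C)[C@@H](Cl)C[C@@H]1Cl | intermediate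
21 | 1,3-bis(triisopropylsilyl)propyne | CC(C)[Si](CC#C[Si](C(C)C)(C(C)C)C(C)C)(C(C)C)C(C)C | starting material
22 | (2S,3S,5S,6S,8R)-6-[(tert-butyldimethylsilyl)oxy]-3,5-dichloro-8-[(1R)-1-(naphthalen-2-ylmethoxy)propyl]-2-[(2Z)-5-(triisopropylsilyl)pent-2-en-4-yn-1-yl]oxocane | CC(C)[Si](C#C/C=C\C[C@@H]1O[C@@H]([C@H](OCc2ccc3ccccc3c2)CC)C[C@H](O[Si](C)(C)C(C)(C)C)[C@@H](Cl)C[C@@H]1Cl)(C(C)C)C(C)C | intermediate
23 | (2S,3S,5S,6S,8R)-3,5-dichloro-6-hydroxy-8-[(1R)-1-(naphthalen-2-ylmethoxy)propyl]-2-[(2Z)-pent-2-en-4-yn-1-yl]oxocane | C#C/C=C\C[C@@H]1O[C@@H]([C@H](OCc2ccc3ccccc3c2)CC)C[C@H](O)[C@@H](Cl)C[C@@H]1Cl | intermediate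
24 | (2S,3S,5S,6S,8R)-6-acetoxy-3,5-dichloro-8-[(1R)-1-(naphthalen-2-ylmethoxy)propyl]-2-[(2Z)-pent-2-en-4-yn-1-yl]oxocane | C#C/C=C\C[C@@H]1O[C@@H]([C@H](OCc2ccc3ccccc3c2)CC)C[C@H](OC(C)=O)[C@@H](Cl)C[C@@H]1Cl | intermediate
25 | (2S,3S,5S,6S,8R)-6-acetoxy-3,5-dichloro-8-[(1R)-1-hydroxypropyl]-2-[(2Z)-pent-2-en-4-yn-1-yl]oxocane | C#C/C=C\C[C@@H]1O[C@@H]([C@H](O)CC)C[C@H](OC(C)=O)[C@@H](Cl)C[C@@H]1Cl | intermediate
26 | (2S,3S,5S,6S,8R)-6-acetoxy-8-[(1S)-1-bromopropyl]-3,5-dichloro-2-[(2Z)-pent-2-en-4-yn-1-yl]oxocane (CNP0251465.4) | C#C/C=C\C[C@@H]1O[C@@H]([C@@H](Br)CC)C[C@H](OC(C)=O)[C@@H](Cl)C[C@@H]1Cl | target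

**Totals.** Total step count: 18. Longest linear sequence: 18 steps (from 1).

**Steps most likely to fail**

Step 6: oligomerisation by intermolecular atom transfer, 7-exo closure, or poor facial selectivity in the chlorine transfer may erode the cyclisation. The fallback sets out from 7 and makes the two bonds in the opposite order. Intermolecular Kharasch addition of methyl trichloroacetate (excess, CuCl/tris(2-pyridylmethyl)amine, 80 °C) to the terminal alkene should give methyl (4S,5S,7R,8R)-5-[(tert-butyldimethylsilyl)oxy]-2,2,4-trichloro-7-hydroxy-8-(naphthalen-2-ylmethoxy)decanoate F1. Hydrolysis of the activated ester (LiOH, THF/H2O, 0 °C) should give (4S,5S,7R,8R)-5-[(tert-butyldimethylsilyl)oxy]-2,2,4-trichloro-7-hydroxy-8-(naphthalen-2-ylmethoxy)decanoic acid F2. Yamaguchi lactonisation (2,4,6-trichlorobenzoyl chloride, Et3N, then DMAP, toluene, high dilution) then closes O1–C2 and the route is rejoined at 10.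

Step 8: poor or reversed facial selectivity in the enolate oxidation would give the wrong C3 configuration. The fallback sets out from 11. If the oxidation gives mainly (3S,5S,6S,8R)-6-[(tert-butyldimethylsilyl)oxy]-5-chloro-3-hydroxy-8-[(1R)-1-(naphthalen-2-ylmethoxy)propyl]oxocan-2-one F3, Mitsunobu inversion with chloroacetic acid (Ph3P, diisopropyl azodicarboxylate, THF) should give (3R,5S,6S,8R)-6-[(tert-butyldimethylsilyl)oxy]-5-chloro-8-[(1R)-1-(naphthalen-2-ylmethoxy)propyl]-2-oxooxocan-3-yl 2-chloroacetate F4. Removal of the chloroacetyl group with thiourea/NaHCO3 in EtOH, under near-neutral conditions that leave the lactone closed, rejoins the route at 13.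

Step 12: participation of the C6 silyloxy oxygen, or elimination, may compete with clean SN2 displacement at the hindered C3 centre. The fallback sets out from 18, which is converted (ClCH2SO2Cl, pyridine, 0 °C) into (2S,3R,5S,6S,8R)-2-allyl-6-[(tert-butyldimethylsilyl)oxy]-5-chloro-8-[(1R)-1-(naphthalen-2-ylmethoxy)propyl]oxocan-3-yl chloromethanesulfonate F5. Displacement of the sulfonate with inversion by a high concentration of chloride (LiCl, DMF, 50 °C) rejoins the route at 19.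

**Further compounds**

F1 | step 6 | methyl (4S,5S,7R,8R)-5-[(tert-butyldimethylsilyl)oxy]-2,2,4-trichloro-7-hydroxy-8-(naphthalen-2-ylmethoxy)decanoate | CC[C@@H](OCc1ccc2ccccc2c1)[C@H](O)C[C@H](O[Si](C)(C)C(C)(C)C)[C@@H](Cl)CC(Cl)(Cl)C(=O)OC
F2 | step 6 | (4S,5S,7R,8R)-5-[(tert-butyldimethylsilyl)oxy]-2,2,4-trichloro-7-hydroxy-8-(naphthalen-2-ylmethoxy)decanoic acid | CC[C@@H](OCc1ccc2ccccc2c1)[C@H](O)C[C@H](O[Si](C)(C)C(C)(C)C)[C@@H](Cl)CC(Cl)(Cl)C(=O)O
F3 | step 8 | (3S,5S,6S,8R)-6-[(tert-butyldimethylsilyl)oxy]-5-chloro-3-hydroxy-8-[(1R)-1-(naphthalen-2-ylmethoxy)propyl]oxocan-2-one | O=C1O[C@@H]([C@H](OCc2ccc3ccccc3c2)CC)C[C@H](O[Si](C)(C)C(C)(C)C)[C@@H](Cl)C[C@@H]1O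
F4 | step 8 | (3R,5S,6S,8R)-6-[(tert-butyldimethylsilyl)oxy]-5-chloro-8-[(1R)-1-(naphthalen-2-ylmethoxy)propyl]-2-oxooxocan-3-yl 2-chloroacetate | O=C1O[C@@H]([C@H](OCc2ccc3ccccc3c2)CC)C[C@H](O[Si](C)(C)C(C)(C)C)[C@@H](Cl)C[C@H]1OC(=O)CCl
F5 | step 12 | (2S,3R,5S,6S,8R)-2-allyl-6-[(tert-butyldimethylsilyl)oxy]-5-chloro-8-[(1R)-1-(naphthalen-2-ylmethoxy)propyl]oxocan-3-yl chloromethanesulfonate | C=CC[C@@H]1O[C@@H]([C@H](OCc2ccc3ccccc3c2)CC)C[C@H](O[Si](C)(C)C(C)(C)C)[C@@H](Cl)C[C@H]1OS(=O)(=O)CCl
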